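## Structural features

The target is a germacranolide: a ten-membered carbocycle (C1–C10) fused trans at C6–C7 to an α-methylene-γ-butyrolactone (lactone oxygen on C6, C12 carbonyl, exocyclic C11=C13). The carbocycle holds two trisubstituted, ring-cis alkenes: C4=C5 with the C15 methyl, and C1=C10, whose C10 carries the C14 aldehyde so that C1=C10–C14=O is an enal. Four contiguous stereocentres run C6(R)–C7(S)–C8(S)–C9(S); O8 is acylated by (S)-2-methylbutanoic acid, O9 is a free hydroxyl, and O8 and O9 are syn. The fragile groups are the two Michael acceptors (α-methylene lactone and enal), the C9 carbinol (allylic and next to the enal), the ester beside a free hydroxyl (acyl migration), and any aldehyde placed next to C7 (epimerisation, migration of C11=C13 into conjugation). The real difficulty is to close a ten-membered ring with two ring-cis alkenes while installing the syn C8/C9 diol in differentiated form directly beside the C1=C10 alkene that bears oxygen at C14. The key step exploits the array O8–C8–C9(O9)–C10(C14)=C1. This is a homoallylic alcohol with an alkoxy group on the allylic carbon, the retron of a γ-alkoxyallylboration that forms C8–C9 and moves the alkene from C9=C10 to C1=C10.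

## Logic of the disconnections

44 to 43: only the O9 protecting group is removed. O9 stays masked until the ester, the lactone and the enal exist, so it can neither lactonise onto C12 nor receive the acyl group from O8. The last step must be an ether cleavage that tolerates an enal and an α-methylene lactone.

43 to 40: the lactone C12–O6 bond is cut and C12 and C14 are taken back to the alcohol level. Both Michael acceptors then arise in one oxidation at the end and are absent from all earlier steps. The oxidant must prefer primary allylic carbinols and the lactol over the secondary C6 carbinol.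

40 to 39 to 36 + 37: the O8–acyl bond is cut. In 36 the C8 hydroxyl is the only free one, so the diol is differentiated without extra steps. The acylation must work on a hindered secondary alcohol without loss of configuration at the α-carbon of 37.

36 to 34 (key): the C8–C9 bond is cut, which opens the ring, removes two stereocentres, returns the alkene to C9=C10 as an enol ether and places boron on C1. The forward step must pass through one chair with C2 axial and C7 equatorial. Three points of the precursor design are set deliberately.
- The enol ether oxygen must be cis to C1; its CIP descriptor is E, although it is the geometry of a (Z)-γ-alkoxyallylboronate.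
- O14 is a silyl ether, not a second benzyl-type ether. It falls with the other silyl groups, so one oxidation makes lactone and enal together and the oxidative ether cleavage comes last, on an electron-poor alkene.
- The β,γ-unsaturated aldehyde 34 is made in the last operation and is not stored.

34 to 33 to 20 + 29: the C8 oxidation level is lowered, then the C1–C10 bond is cut together with the C1–B bond (lithiation–borylation). This sets C1 by reagent control and brings in the enol ether with its geometry already fixed. A CuCl-catalysed SN2′ borylation of the corresponding enal acetal was set aside because it is expected to favour the opposite enol ether geometry and is untested on a 2-substituted alkene. The C8 oxygen needs a group that survives s-BuLi and leaves without acid, fluoride or oxidant; a trimethylsilyl ether is chosen.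

29 to 27 to 26 to 25 to 23 to 21 + 22: the C–B and C–Br bonds and the O9–C9 bond are cut. The geometry comes from the α-bromo-β-alkoxyacrylate 25, in which bromine sits cis to the ether oxygen. Every later step must retain that geometry.

20 to 19 to 18 to 17 to 6 + 14: the C6–C7 bond is cut as an aldol. One auxiliary-controlled step sets C6 and C7, and C8 arrives as the acyl carbon, one reduction away from the alcohol. The aldol must react at the α-carbon of a dienolate and must not isomerise the Z enal.

14 to 11 + 12, and 11 to 7: the N-acyl bond and the C7–C8 bond (carboxylation) are cut. The five carbons C7, C8, C11, C12, C13 come from methallyl alcohol and CO2. The hydroxy acid must be silylated before it can lactonise.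

6 to 5 to 4 to 3 to 1: the C1 terminus is traced to the remote alkene of 1. The Z C4=C5 alkene and the C15 methyl are bought with the starting material. The cleavage must spare the alkene next to the acetate.

## Other disconnections considered

Alternative 1: The cut is C1–C2, between the sp2 carbon of the future enal and its sp3 neighbour. The seco diiodide A2 already carries the lactone, the ester and the C9/C14 acetonide. Zinc dust and LiCl would turn its primary C2 iodide into an alkylzinc iodide (RZnI), and Pd(PPh3)4 would couple this with the C1 alkenyl iodide to give A1.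
- In favour: the C1=C10 geometry is fixed in the alkenyl iodide and carried through with retention. This is better than the chosen plan, where that geometry is decided in the ring-closing transition state. Only acetonide cleavage and C14 oxidation remain after A1, two steps against four, which is also better.
- Against: the closure creates no stereocentre, so C6, C7 and the syn diol must all be set on an open chain by separate intermolecular steps. The α-methylene lactone is exposed to zinc metal and to an alkylzinc. Reductive elimination from an eleven-membered palladacycle with two ring-cis alkenes must outrun β-hydride elimination, protodezincation and dimerisation.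
- Comparison: the reaction class is well known and its use for a ring is an extension of scale, so on precedent it is the equal of the chosen step or better. On structure it gives one bond, where the chosen step gives one bond, two stereocentres and the oxygen differentiation. On step count the longer way to A2 should cancel the shorter end game.

Alternative 2: The cut is C6–C7, reached through the thirteen-membered diallyl ether A4 in which oxygen links C6 and C13. n-BuLi would deprotonate C6; the [2,3]-sigmatropic shift would form C6–C7, break O–C13, create C11=C13 and contract the ring to A3.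
- In favour: a thirteen-membered ether is easier to close than a ten-membered carbocycle, which is better than the chosen plan on strain and entropy of ring closure. C6 and C7 are set together, C6–OH emerges free for lactonisation, and the acetonide fixes the C1=C10 geometry and the diol beforehand.
- Against: two allylic ether methylenes (C6 and C13) compete for the base, and a [1,2]-shift is an alternative path. The sense of C6/C7 relative to C8/C9 depends on the transannular conformation, with no reagent to enforce it. The strong base excludes the ester, so O8 travels as a silyl ether that must later be freed beside the triethylsilyl ether. The acetonide needs acid at a late stage.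
- Comparison: transannular ring contractions of macrocyclic allyl ethers are precedented in kind, so on precedent the alternative is equal or better. On stereocontrol it is weaker than chirality transfer from a reagent-set centre. About six steps would follow A3, against four after the chosen key step.

Alternative 3: The cut is C5–C6. The seco iodo aldehyde A6 holds a (Z)-alkenyl iodide at C5, the aldehyde at C6, the ester and the silyl ethers. CrCl2 with catalytic NiCl2 would convert the C–I bond into an alkenylchromium species of trivalent chromium, which adds to the aldehyde to give A5.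
- In favour: this is the most thoroughly precedented way to close a medium ring onto an aldehyde, which is better than the chosen plan. It tolerates the ester and silyl ethers, keeps the Z geometry of C4=C5 and delivers C6–OH free. The acid side chain is on before the ring closes. The end game (desilylation, lactonisation, C14 oxidation) is about as long as the chosen one, which is equal.
- Against: the C6 configuration arises in the closure under substrate control from C7 alone, and the wrong epimer would cost an inversion. The C6 aldehyde is as easily epimerised at C7 as the C8 aldehyde of the chosen plan, which is equal. CrCl2 is needed in large excess. A6 must already contain the differentiated syn diol and the trisubstituted C1=C10 alkene, each needing its own stereoselective steps, so the sequence before the key step is longer.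
- Comparison: the alternative is stronger on precedent, the chosen plan on what the ring closure itself builds.

Key step: step 18

Remark: positions are given in germacrane numbers throughout; in 29 and 31–34 the ether oxygen is cis to the boron-bearing carbon across C9=C10 (CIP descriptor E, geometry of a (Z)-γ-alkoxyallylboronate); neryl acetate, the commercial acetate of nerol, is taken as the entry point.
Abbreviations: TIB = 2,4,6-triisopropylbenzoyl, TBS = tert-butyldimethylsilyl, TMS = trimethylsilyl, PMB = 4-methoxybenzyl, pin = pinacolato.

## Route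

Step 1
Reactants: 1 neryl acetate
Product: 3 (2Z)-6-hydroxy-3-methylhex-2-en-1-yl acetate, via aldehyde 2 (not isolated)
Conditions: O3, pyridine, CH2Cl2, −78 °C; then NaBH4, MeOH, 0 °C
Reagents that add atoms: ozone, [O-][O+]=O
Why: Chemoselective ozonolysis: the remote trisubstituted alkene is more electron-rich than the one deactivated by the allylic acetate and should be cleaved first; pyridine converts the carbonyl oxide directly into the aldehyde, which NaBH4 reduces in the same flask. The Z alkene is not touched.

Step 2
Reactants: 3 (2Z)-6-hydroxy-3-methylhex-2-en-1-yl acetate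
Product: 4 (4Z)-6-acetoxy-4-methylhex-4-en-1-yl 2,4,6-triisopropylbenzoate
Conditions: 2,4,6-i-Pr3C6H2COCl, Et3N, DMAP (cat.), CH2Cl2, 40 °C
Reagents that add atoms: 2,4,6-triisopropylbenzoyl chloride, CC(C)c1cc(C(C)C)c(C(=O)Cl)c(C(C)C)c1
Why: Acylation of the primary alcohol; the hindered benzoate later directs α-lithiation and acts as leaving group, and it is inert to the base, hydride and boron reagents used in between.

Step 3
Reactants: 4 (4Z)-6-acetoxy-4-methylhex-4-en-1-yl 2,4,6-triisopropylbenzoate
Product: 5 (4Z)-6-hydroxy-4-methylhex-4-en-1-yl 2,4,6-triisopropylbenzoate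
Conditions: K2CO3, MeOH, 0 °C to rt
Reagents that add atoms: none
Why: Base-catalysed methanolysis removes the unhindered acetate; the benzoate carbonyl is shielded by two ortho isopropyl groups and should not transesterify.

Step 4
Reactants: 5 (4Z)-6-hydroxy-4-methylhex-4-en-1-yl 2,4,6-triisopropylbenzoate
Product: 6 (4Z)-4-methyl-6-oxohex-4-en-1-yl 2,4,6-triisopropylbenzoate
Conditions: TEMPO (cat.), PhI(OAc)2, CH2Cl2, rt
Reagents that add atoms: none
Why: TEMPO/PhI(OAc)2 oxidation (oxoammonium mechanism) of the primary allylic alcohol stops at the enal and, being free of base, should leave the Z geometry intact.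

Step 5
Reactants: 7 2-methylprop-2-en-1-ol
Product: 11 3-{[(tert-butyldimethylsilyl)oxy]methyl}but-3-enoic acid, via dilithiated methallyl alcohol 8 (not isolated), via dilithium carboxylate alkoxide 9 (not isolated), via bis-silyl derivative 10 (not isolated)
Conditions: n-BuLi (2.2 equiv), TMEDA, Et2O, 0 °C to rt; CO2, −78 °C; TBSCl, imidazole, DMF, rt; K2CO3, MeOH/H2O, rt, then pH 5
Reagents that add atoms: carbon dioxide, O=C=O; tert-butyldimethylsilyl chloride, CC(C)(C)[Si](C)(C)Cl
Why: Alkoxide-directed allylic metalation gives the O,C-dianion, which is carboxylated at carbon; silylating both oxygens before any acidification prevents lactonisation, and mild base then cleaves only the labile silyl ester.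

Step 6
Reactants: 11 3-{[(tert-butyldimethylsilyl)oxy]methyl}but-3-enoic acid; 12 (S)-4-benzyloxazolidin-2-one
Product: 14 (S)-4-benzyl-3-(3-{[(tert-butyldimethylsilyl)oxy]methyl}but-3-enoyl)oxazolidin-2-one, via mixed pivalic anhydride 13 (not isolated)
Conditions: t-BuCOCl, Et3N, THF, −20 °C; then 12/n-BuLi (THF, −78 °C), −78 to 0 °C
Reagents that add atoms: none
Why: N-acylation of the lithiated oxazolidinone at the less hindered carbonyl of the mixed anhydride; the low temperature keeps the β,γ-alkene from moving into conjugation.

Step 7
Reactants: 6 (4Z)-4-methyl-6-oxohex-4-en-1-yl 2,4,6-triisopropylbenzoate; 14 N-acyloxazolidinone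
Product: 17 syn-aldol adduct (acyl chain 2S,3R,4Z; C6 hydroxyl; C7 bearing the 2-propenyl arm), via Z-boron enolate 15 (not isolated), via boron aldolate 16 (not isolated)
Conditions: n-Bu2BOTf, i-Pr2NEt, CH2Cl2, −78 to 0 °C; 6, −78 to −20 °C; pH 7 buffer, MeOH, H2O2, 0 °C
Reagents that add atoms: none
Why: Evans syn aldol: the Z-(O)-boron dienolate reacts at its α-carbon through a Zimmerman–Traxler chair on the face away from the benzyl group. This sets C6 and C7 in the required absolute sense (O6 and the 2-propenyl arm syn, the relation of the trans lactone). The enal should react 1,2 and keep its Z geometry at low temperature.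

Step 8
Reactants: 17 syn-aldol adduct
Product: 18 C6 O-TBS ether of 17
Conditions: TBSOTf, 2,6-lutidine, CH2Cl2, −78 to 0 °C
Reagents that add atoms: tert-butyldimethylsilyl trifluoromethanesulfonate, CC(C)(C)[Si](C)(C)OS(=O)(=O)C(F)(F)F
Why: Silylation of the hindered secondary carbinol with the silyl triflate; the low temperature avoids retro-aldol cleavage.

Step 9
Reactants: 18 C6 O-TBS ether
Product: 19 (4Z,6R,7R)-6-(TBS-oxy)-7-(hydroxymethyl)-4-methyl-8-[(TBS-oxy)methyl]nona-4,8-dien-1-yl 2,4,6-triisopropylbenzoate (C8 alcohol)
Conditions: LiBH4, MeOH (1 equiv), THF, 0 °C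
Reagents that add atoms: none
Why: Reductive cleavage of the imide by LiBH4: hydride attacks the exocyclic carbonyl and releases the auxiliary; the hindered benzoate and the silyl ethers should not be reduced.

Step 10
Reactants: 19 C8 alcohol
Product: 20 C8 O-TMS ether of 19
Conditions: TMSCl, Et3N, CH2Cl2, 0 °C; non-aqueous work-up
Reagents that add atoms: chlorotrimethylsilane, C[Si](C)(C)Cl
Why: Trimethylsilylation masks the only hydroxyl for the organolithium step with a group that mild methanolysis can later remove without acid, fluoride or oxidant.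

Step 11
Reactants: 21 methyl propiolate; 22 4-methoxybenzyl alcohol
Product: 23 methyl (E)-3-[(4-methoxybenzyl)oxy]acrylate
Conditions: N-methylmorpholine (cat.), CH2Cl2, rt
Reagents that add atoms: none
Why: Amine-catalysed oxa-Michael addition of the alcohol to the ynoate, which gives the E β-alkoxyacrylate.

Step 12
Reactants: 23 methyl (E)-3-[(4-methoxybenzyl)oxy]acrylate
Product: 25 methyl (Z)-2-bromo-3-[(4-methoxybenzyl)oxy]acrylate, via 2,3-dibromo ester 24 (not isolated)
Conditions: Br2 (1.0 equiv), CH2Cl2, −78 °C; Et3N, −78 to 0 °C
Reagents that add atoms: bromine, BrBr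
Why: Bromine addition to the push–pull alkene followed by dehydrobromination; the product should settle with the ether oxygen trans to the ester, which places bromine cis to that oxygen as later needed between boron and O9. One equivalent at low temperature spares the anisyl ring.

Step 13
Reactants: 25 methyl (Z)-2-bromo-3-[(4-methoxybenzyl)oxy]acrylate
Product: 26 (Z)-2-bromo-3-[(4-methoxybenzyl)oxy]prop-2-en-1-ol
Conditions: i-Bu2AlH (2.2 equiv), CH2Cl2, −78 °C; neutral aqueous work-up
Reagents that add atoms: none
Why: 1,2-Reduction of the ester; once the push–pull conjugation is gone the alkene geometry is locked.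

Step 14
Reactants: 26 (Z)-2-bromo-3-[(4-methoxybenzyl)oxy]prop-2-en-1-ol
Product: 27 TBS ether of 26
Conditions: TBSCl, imidazole, CH2Cl2, 0 °C
Reagents that add atoms: tert-butyldimethylsilyl chloride, CC(C)(C)[Si](C)(C)Cl
Why: Silylation under mild base protects the acid-sensitive allylic alcohol without risk of dehydrobromination.

Step 15
Reactants: 27 TBS ether of the bromo enol ether; 28 bis(pinacolato)diboron
Product: 29 alkenyl pinacol boronate (B on C10, cis to the PMB-oxy group on C9; C14 as CH2OTBS)
Conditions: PdCl2(PPh3)2 (3 mol %), PPh3, KOPh, toluene, 50 °C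
Reagents that add atoms: none
Why: Miyaura borylation of the alkenyl bromide (oxidative addition, transmetalation, reductive elimination) proceeds with retention, so boron takes the place of bromine cis to the ether oxygen.

Step 16
Reactants: 20 C8 O-TMS ether; 29 alkenyl pinacol boronate
Product: 33 (1R)-allylboronate with free C8 hydroxyl (C1 Bpin; C9=C10 enol ether with O9-PMB cis to C1; O6/O12/O14 TBS), via α-lithiated benzoate 30 (not isolated), via lithium boronate complex 31 (not isolated), via silylated allylboronate 32 (not isolated)
Conditions: s-BuLi, (−)-sparteine, Et2O, −78 °C; 29, −78 °C, then 35 °C; K2CO3, MeOH, 0 °C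
Reagents that add atoms: none
Why: Sparteine-mediated lithiation–borylation: s-BuLi/(−)-sparteine should remove the pro-S hydrogen next to the benzoate oxygen, and the boronate is captured with retention. The alkenyl group then shifts from boron to carbon with inversion and loss of the benzoate, giving the 1R boronate with the alkene geometry of 29 unchanged. Methanolysis then frees only the trimethylsilyl ether.

Step 17
Reactants: 33 (1R)-allylboronate with free C8 hydroxyl
Product: 34 seco aldehyde (C8 aldehyde; 1R Bpin; enol ether O9-PMB cis to C1; O6/O12/O14 TBS)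
Conditions: Dess–Martin periodinane, NaHCO3, CH2Cl2, 0 °C; filtered and used at once
Reagents that add atoms: none
Why: Buffered Dess–Martin oxidation is neutral enough for the enol ether, the allylboronate and the epimerisable β,γ-unsaturated aldehyde; the crude aldehyde is diluted immediately so that bimolecular allylboration cannot compete.

Step 18
Reactants: 34 seco aldehyde
Product: 36 ten-membered carbocycle (6R,7R,8S,9S; free C8 hydroxyl; O9-PMB; O6/O12/O14 TBS; ring-cis C1=C10 and C4=C5), via pinacol borate ester 35 (not isolated)
Conditions: toluene (0.5–1 mM, slow addition), 4 Å MS, 80 °C; then aq NaHCO3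
Reagents that add atoms: none
Why: Proposed new method: an intramolecular γ-alkoxyallylboration in which boron binds the C8 carbonyl oxygen and C9 attacks C8 through a six-membered chair (B, O, C8, C9, C10, C1) on the boron-bearing face of C9=C10, the double bond moving to C1=C10 and borate 35 being hydrolysed on work-up; the closest known reactions are thermal additions of α-substituted γ-alkoxyallyl pinacol boronates to aldehydes and intramolecular allylborations that close five- to seven-membered rings, and a ten-membered closure through a tether on the boron-bearing carbon is not documented. The one ring formed is the ten-membered carbocycle, closed by C8–C9 bond formation while the six-atom chain C2–C7 bridges the 1,4-positions (C1 and C8) of the chair, a span that only an axial/equatorial pair of exit bonds can reach. C9 is set by chirality transfer from C1: with C2 axial, the 1R boronate presents to C8 the face of C9 that gives 9S. C8 is set by the chair itself: C7 equatorial on the aldehyde carbon and the ether oxygen cis to C1 give the syn 8S,9S pair. The selectivity needed is C2 axial with C7 equatorial (ring-cis C1=C10) over C2 equatorial with C7 axial (ring-trans alkene and C9 epimer). It should be favoured because the pinacol ligand penalises an axial aldehyde substituent and because the C14 group on C10 clashes with an equatorial C2, at the cost of one 1,3-diaxial contact between C2 and the small O9. High dilution suppresses bimolecular addition; if the thermal rate is too low, catalytic (PhO)2P(O)OH, which accelerates pinacol allylboronate additions through the same chair, can be added.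

Step 19
Reactants: 36 ten-membered carbocycle; 37 (S)-2-methylbutanoic acid
Product: 39 C8 (S)-2-methylbutanoate of 36, via Yamaguchi mixed anhydride 38 (not isolated)
Conditions: 2,4,6-Cl3C6H2COCl, Et3N, toluene, rt; then 36, DMAP, rt
Reagents that add atoms: none
Why: Yamaguchi esterification: DMAP attacks the aliphatic carbonyl of the mixed anhydride and the acylpyridinium acylates C8, the only free hydroxyl; room temperature without ketene formation should preserve the S configuration of the acid.

Step 20
Reactants: 39 C8 ester
Product: 40 triol (free C6, C12 and C14 hydroxyls; O9-PMB; C8 ester)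
Conditions: HF·pyridine, pyridine, THF, 0 °C to rt
Reagents that add atoms: none
Why: Buffered fluoride cleavage of all three silyl ethers; the PMB ether, the ester and the alkenes are inert, and no base is present to promote acyl migration.

Step 21
Reactants: 40 triol
Product: 43 O9-PMB ether of the target (lactone and C14 aldehyde in place), via dialdehyde 41 (not isolated), via lactol 42 (not isolated)
Conditions: TEMPO (20 mol %), PhI(OAc)2 (3.5 equiv), CH2Cl2, rt
Reagents that add atoms: none
Why: Oxoammonium oxidation takes both primary allylic alcohols to aldehydes; the C12 aldehyde closes onto O6 as a five-membered lactol that is oxidised on to the lactone, while O9 (ether) and O8 (ester) cannot compete. The secondary C6 carbinol is expected to cyclise faster than it is oxidised.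

Step 22
Reactants: 43 O9-PMB ether of the target
Product: 44 target CNP0168436.1 (6R,7S,8S,9S; S side chain)
Conditions: DDQ, CH2Cl2/pH 7 buffer, 0 °C to rt
Reagents that add atoms: none
Why: Oxidative cleavage of the PMB ether by DDQ (hydride abstraction, hydrolysis of the oxocarbenium ion) at neutral pH; the neighbouring alkene is now part of an enal and should not be oxidised, and the mild conditions avoid acyl migration from O8 to O9.

## Compound list

1 | neryl acetate, (2Z)-3,7-dimethylocta-2,6-dien-1-yl acetate | CC(C)=CCC/C(C)=C\COC(C)=O | starting material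
2 | (2Z)-3-methyl-6-oxohex-2-en-1-yl acetate | CC(=O)OC/C=C(/C)CCC=O | intermediate (not isolated)
3 | (2Z)-6-hydroxy-3-methylhex-2-en-1-yl acetate | CC(=O)OC/C=C(/C)CCCO | intermediate
4 | (4Z)-6-acetoxy-4-methylhex-4-en-1-yl 2,4,6-triisopropylbenzoate | CC(=O)OC/C=C(/C)CCCOC(=O)c1c(C(C)C)cc(C(C)C)cc1C(C)C | intermediate
5 | (4Z)-6-hydroxy-4-methylhex-4-en-1-yl 2,4,6-triisopropylbenzoate | OC/C=C(/C)CCCOC(=O)c1c(C(C)C)cc(C(C)C)cc1C(C)C | intermediate
6 | (4Z)-4-methyl-6-oxohex-4-en-1-yl 2,4,6-triisopropylbenzoate | O=C/C=C(/C)CCCOC(=O)c1c(C(C)C)cc(C(C)C)cc1C(C)C | intermediate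
7 | 2-methylprop-2-en-1-ol | C=C(C)CO | starting material
8 | dilithiated methallyl alcohol | [Li]CC(=C)CO[Li] | intermediate (not isolated)
9 | dilithium 3-(oxidomethyl)but-3-enoate | C=C(CO[Li])CC(=O)O[Li] | intermediate (not isolated)
10 | tert-butyldimethylsilyl 3-{[(tert-butyldimethylsilyl)oxy]methyl}but-3-enoate | C=C(CO[Si](C)(C)C(C)(C)C)CC(=O)O[Si](C)(C)C(C)(C)C | intermediate (not isolated)
11 | 3-{[(tert-butyldimethylsilyl)oxy]methyl}but-3-enoic acid | C=C(CO[Si](C)(C)C(C)(C)C)CC(=O)O | intermediate
12 | (S)-4-benzyloxazolidin-2-one | O=C1N[C@@H](Cc2ccccc2)CO1 | starting material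
13 | mixed anhydride of 11 and pivalic acid | C=C(CO[Si](C)(C)C(C)(C)C)CC(=O)OC(=O)C(C)(C)C | intermediate (not isolated)
14 | (S)-4-benzyl-3-(3-{[(tert-butyldimethylsilyl)oxy]methyl}but-3-enoyl)oxazolidin-2-one | C=C(CO[Si](C)(C)C(C)(C)C)CC(=O)N1C(=O)OC[C@@H]1Cc1ccccc1 | intermediate
15 | Z-(O)-dibutylboron enolate of 14 | CCCCB(CCCC)O/C(=C\C(=C)CO[Si](C)(C)C(C)(C)C)N1C(=O)OC[C@@H]1Cc1ccccc1 | intermediate (not isolated)
16 | O6-dibutylboron aldolate of 17 | O=C(N1C(=O)OC[C@@H]1Cc1ccccc1)[C@@H](C(=C)CO[Si](C)(C)C(C)(C)C)[C@H](OB(CCCC)CCCC)/C=C(/C)CCCOC(=O)c1c(C(C)C)cc(C(C)C)cc1C(C)C | intermediate (not isolated)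
17 | (4S)-4-benzyl-3-[(2S,3R,4Z)-3-hydroxy-5-methyl-2-(3-{[tert-butyldimethylsilyl]oxy}prop-1-en-2-yl)-8-(2,4,6-triisopropylbenzoyloxy)oct-4-enoyl]oxazolidin-2-one | O=C(N1C(=O)OC[C@@H]1Cc1ccccc1)[C@@H](C(=C)CO[Si](C)(C)C(C)(C)C)[C@H](O)/C=C(/C)CCCOC(=O)c1c(C(C)C)cc(C(C)C)cc1C(C)C | intermediate
18 | C6 O-TBS ether of 17 | O=C(N1C(=O)OC[C@@H]1Cc1ccccc1)[C@@H](C(=C)CO[Si](C)(C)C(C)(C)C)[C@H](O[Si](C)(C)C(C)(C)C)/C=C(/C)CCCOC(=O)c1c(C(C)C)cc(C(C)C)cc1C(C)C | intermediate
19 | (4Z,6R,7R)-6-(TBS-oxy)-7-(hydroxymethyl)-4-methyl-8-[(TBS-oxy)methyl]nona-4,8-dien-1-yl 2,4,6-triisopropylbenzoate | OC[C@@H](C(=C)CO[Si](C)(C)C(C)(C)C)[C@H](O[Si](C)(C)C(C)(C)C)/C=C(/C)CCCOC(=O)c1c(C(C)C)cc(C(C)C)cc1C(C)C | intermediate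
20 | C8 O-TMS ether of 19 | C[Si](C)(C)OC[C@@H](C(=C)CO[Si](C)(C)C(C)(C)C)[C@H](O[Si](C)(C)C(C)(C)C)/C=C(/C)CCCOC(=O)c1c(C(C)C)cc(C(C)C)cc1C(C)C | intermediate
21 | methyl propiolate | C#CC(=O)OC | starting material
22 | 4-methoxybenzyl alcohol | COc1ccc(CO)cc1 | starting material
23 | methyl (E)-3-[(4-methoxybenzyl)oxy]acrylate | COC(=O)/C=C/OCc1ccc(OC)cc1 | intermediate
24 | methyl 2,3-dibromo-3-[(4-methoxybenzyl)oxy]propanoate | COC(=O)C(Br)C(Br)OCc1ccc(OC)cc1 | intermediate (not isolated)
25 | methyl (Z)-2-bromo-3-[(4-methoxybenzyl)oxy]acrylate | COC(=O)/C(Br)=C/OCc1ccc(OC)cc1 | intermediate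
26 | (Z)-2-bromo-3-[(4-methoxybenzyl)oxy]prop-2-en-1-ol | OC/C(Br)=C/OCc1ccc(OC)cc1 | intermediate
27 | tert-butyl{[(2Z)-2-bromo-3-[(4-methoxybenzyl)oxy]prop-2-en-1-yl]oxy}dimethylsilane | CC(C)(C)[Si](C)(C)OC/C(Br)=C/OCc1ccc(OC)cc1 | intermediate
28 | bis(pinacolato)diboron | CC1(C)OB(OC1(C)C)B1OC(C)(C)C(C)(C)O1 | starting material
29 | 2-[(1E)-3-(TBS-oxy)-1-[(4-methoxybenzyl)oxy]prop-1-en-2-yl]-4,4,5,5-tetramethyl-1,3,2-dioxaborolane (B cis to the ether oxygen) | COc1ccc(CO/C=C(/CO[Si](C)(C)C(C)(C)C)B2OC(C)(C)C(C)(C)O2)cc1 | intermediate
30 | (1S)-1-lithio derivative of 20 | C[Si](C)(C)OC[C@@H](C(=C)CO[Si](C)(C)C(C)(C)C)[C@H](O[Si](C)(C)C(C)(C)C)/C=C(/C)CC[C@H]([Li])OC(=O)c1c(C(C)C)cc(C(C)C)cc1C(C)C | intermediate (not isolated)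
31 | lithium boronate complex of 30 and 29 | C[Si](C)(C)OC[C@@H](C(=C)CO[Si](C)(C)C(C)(C)C)[C@H](O[Si](C)(C)C(C)(C)C)/C=C(/C)CC[C@@H](OC(=O)c1c(C(C)C)cc(C(C)C)cc1C(C)C)[B-]1(OC(C)(C)C(C)(C)O1)/C(CO[Si](C)(C)C(C)(C)C)=C\OCc1ccc(OC)cc1.[Li+] | intermediate (not isolated)
32 | (1R)-allylboronate, C8 O-TMS | C[Si](C)(C)OC[C@@H](C(=C)CO[Si](C)(C)C(C)(C)C)[C@H](O[Si](C)(C)C(C)(C)C)/C=C(/C)CC[C@@H](B1OC(C)(C)C(C)(C)O1)/C(CO[Si](C)(C)C(C)(C)C)=C\OCc1ccc(OC)cc1 | intermediate (not isolated)
33 | (1R)-allylboronate, C8 hydroxyl free | OC[C@@H](C(=C)CO[Si](C)(C)C(C)(C)C)[C@H](O[Si](C)(C)C(C)(C)C)/C=C(/C)CC[C@@H](B1OC(C)(C)C(C)(C)O1)/C(CO[Si](C)(C)C(C)(C)C)=C\OCc1ccc(OC)cc1 | intermediate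
34 | seco aldehyde (1R,6R,7S): C8 aldehyde, C1 Bpin, enol ether O9-PMB cis to C1 | O=C[C@@H](C(=C)CO[Si](C)(C)C(C)(C)C)[C@H](O[Si](C)(C)C(C)(C)C)/C=C(/C)CC[C@@H](B1OC(C)(C)C(C)(C)O1)/C(CO[Si](C)(C)C(C)(C)C)=C\OCc1ccc(OC)cc1 | intermediate
35 | O8 pinacol borate ester of 36 | C=C(CO[Si](C)(C)C(C)(C)C)[C@H]1[C@H](O[Si](C)(C)C(C)(C)C)/C=C(/C)CC/C=C(/CO[Si](C)(C)C(C)(C)C)[C@H](OCc2ccc(OC)cc2)[C@H]1OB1OC(C)(C)C(C)(C)O1 | intermediate (not isolated)
36 | ten-membered carbocycle (6R,7R,8S,9S): C8 OH, O9-PMB, O6/O12/O14 TBS | C=C(CO[Si](C)(C)C(C)(C)C)[C@H]1[C@H](O[Si](C)(C)C(C)(C)C)/C=C(/C)CC/C=C(/CO[Si](C)(C)C(C)(C)C)[C@H](OCc2ccc(OC)cc2)[C@H]1O | intermediate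
37 | (S)-2-methylbutanoic acid | CC[C@H](C)C(=O)O | starting material
38 | (S)-2-methylbutanoic 2,4,6-trichlorobenzoic anhydride | CC[C@H](C)C(=O)OC(=O)c1c(Cl)cc(Cl)cc1Cl | intermediate (not isolated)
39 | C8 (S)-2-methylbutanoate of 36 | C=C(CO[Si](C)(C)C(C)(C)C)[C@H]1[C@H](O[Si](C)(C)C(C)(C)C)/C=C(/C)CC/C=C(/CO[Si](C)(C)C(C)(C)C)[C@H](OCc2ccc(OC)cc2)[C@H]1OC(=O)[C@@H](C)CC | intermediate
40 | triol: C6, C12, C14 hydroxyls free; O9-PMB; C8 ester | C=C(CO)[C@H]1[C@H](O)/C=C(/C)CC/C=C(/CO)[C@H](OCc2ccc(OC)cc2)[C@H]1OC(=O)[C@@H](C)CC | intermediate
41 | C12,C14-dialdehyde with free C6 hydroxyl | C=C(C=O)[C@H]1[C@H](O)/C=C(/C)CC/C=C(/C=O)[C@H](OCc2ccc(OC)cc2)[C@H]1OC(=O)[C@@H](C)CC | intermediate (not isolated)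
42 | C12 lactol (both anomers) with C14 aldehyde | C=C1C(O)O[C@@H]2/C=C(/C)CC/C=C(/C=O)[C@H](OCc3ccc(OC)cc3)[C@@H](OC(=O)[C@@H](C)CC)[C@@H]12 | intermediate (not isolated)
43 | O9-PMB ether of the target | C=C1C(=O)O[C@@H]2/C=C(/C)CC/C=C(/C=O)[C@H](OCc3ccc(OC)cc3)[C@@H](OC(=O)[C@@H](C)CC)[C@@H]12 | intermediate
44 | CNP0168436.1 (6R,7S,8S,9S; 8-O-(S)-2-methylbutanoyl) | C=C1C(=O)O[C@@H]2/C=C(/C)CC/C=C(/C=O)[C@H](O)[C@@H](OC(=O)[C@@H](C)CC)[C@@H]12 | target

## Step count and least certain steps

Total step count: 22 (main line and both branches). Longest linear sequence: 15 steps, from 1 through steps 1–4, 7–10 and 16–22.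

Step 18 (key step). The ring closure may pass through the other bridged chair (C2 equatorial, C7 axial), which would give the ring-trans alkene and the C9 epimer. It may also be so slow that bimolecular addition, epimerisation at C7 or migration of the C11=C13 bond into conjugation take over. The causes are the 1,3-diaxial contact between C2 and O9 in the required chair and the low effective molarity of a ten-membered ring. Fallback with known chemistry: the C8–C9 bond and the syn diol are made intermolecularly and the ring is closed by olefin metathesis at C1=C10. It sets out from aldehyde 2, isolated by omitting NaBH4 in step 1. Wittig methylenation (Ph3P=CH2, THF, −78 °C) would give dienyl acetate F1, methanolysis (K2CO3, MeOH) dienol F2, and TEMPO/PhI(OAc)2 dienal F3. The Evans aldol with 14 under the conditions of step 7 would give aldol adduct F4, silylation (TBSOTf, 2,6-lutidine) silyl ether F5, LiBH4 primary alcohol F6, and Dess–Martin oxidation aldehyde F7. Separately, Matteson homologation of 29 (ClCH2I, n-BuLi, THF, −78 °C to rt) would give allylboronate F8 with the ether oxygen still cis to the boron-bearing carbon. F7 and F8 would combine in concentrated toluene at rt to 40 °C through the usual chair to give the syn C8/C9 arrangement in triene F9. The facial sense relative to C7 rests on substrate control, or on a chiral phosphoric acid catalyst if that is insufficient. Ring-closing metathesis of F9 (second-generation Grubbs catalyst, toluene, 1 mM, 80 °C) between the C1 vinyl group and the C10 methylene should close the ring-cis alkene and come back to the route at 36.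

Step 16. Capture of the hindered, electron-rich alkenylboronate by the bulky lithiated benzoate may be slow or reversible, so the carbenoid decomposes or is protonated before the 1,2-shift. Both partners are sterically crowded at boron. Fallback: the order of bond formation at boron is reversed. It sets out from 20, which is lithiated as before and trapped with i-PrOBpin to give α-boryl benzoate F10 (retention). Alkenyllithium F11, made from bromide 27 with t-BuLi in Et2O at −78 °C, is then added. This small nucleophile should reach the unhindered boron easily and form the same complex 31, which rearranges to 32; methanolysis comes back to the route at 33.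

Step 12. Competing electrophilic bromination of the anisyl ring, or loss of the PMB group to HBr before the base is added, may erode the yield, because the ring is nearly as nucleophilic as the push–pull alkene. Fallback: the bromine is introduced before the PMB group. It sets out from 22. Commercial methyl (E)-3-methoxyacrylate F12 is brominated and dehydrobrominated (Br2; Et3N) to methyl (Z)-2-bromo-3-methoxyacrylate F13. Acid-catalysed alkoxy exchange of F13 with 22 (PPTS, toluene, removal of methanol; addition–elimination) comes back to the route at 25.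

Step 1. Over-oxidation, that is cleavage of the second alkene, may occur because the rate difference between the two trisubstituted alkenes is only moderate. Fallback: the two alkenes are told apart by epoxidation. It sets out from 1. mCPBA (CH2Cl2, 0 °C) epoxidises the more nucleophilic remote alkene to epoxide F14. HIO4 (THF/H2O) cleaves F14 to aldehyde 2, and NaBH4 comes back to the route at 3.

## Further compounds

F1 | step 18 | (2Z)-3-methylhepta-2,6-dien-1-yl acetate | CC(=O)OC/C=C(/C)CCC=C
F2 | step 18 | (2Z)-3-methylhepta-2,6-dien-1-ol | OC/C=C(/C)CCC=C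
F3 | step 18 | (2Z)-3-methylhepta-2,6-dienal | O=C/C=C(/C)CCC=C
F4 | step 18 | syn-aldol adduct of F3 and 14 | O=C(N1C(=O)OC[C@@H]1Cc1ccccc1)[C@@H](C(=C)CO[Si](C)(C)C(C)(C)C)[C@H](O)/C=C(/C)CCC=C
F5 | step 18 | C6 O-TBS ether of F4 | O=C(N1C(=O)OC[C@@H]1Cc1ccccc1)[C@@H](C(=C)CO[Si](C)(C)C(C)(C)C)[C@H](O[Si](C)(C)C(C)(C)C)/C=C(/C)CCC=C
F6 | step 18 | C8 primary alcohol with C1 vinyl terminus | OC[C@@H](C(=C)CO[Si](C)(C)C(C)(C)C)[C@H](O[Si](C)(C)C(C)(C)C)/C=C(/C)CCC=C
F7 | step 18 | C8 aldehyde with C1 vinyl terminus | O=C[C@@H](C(=C)CO[Si](C)(C)C(C)(C)C)[C@H](O[Si](C)(C)C(C)(C)C)/C=C(/C)CCC=C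
F8 | step 18 | pinacol [(E)-3-[(4-methoxybenzyl)oxy]-2-[(TBS-oxy)methyl]allyl]boronate | COc1ccc(CO/C=C(/CO[Si](C)(C)C(C)(C)C)CB2OC(C)(C)C(C)(C)O2)cc1
F9 | step 18 | acyclic triene with syn C8 hydroxyl and C9 PMB ether | C=C(CO[Si](C)(C)C(C)(C)C)[C@@H]([C@H](O[Si](C)(C)C(C)(C)C)/C=C(/C)CCC=C)[C@H](O)[C@@H](OCc1ccc(OC)cc1)C(=C)CO[Si](C)(C)C(C)(C)C
F10 | step 16 | (1S)-1-(pinacolatoboryl) derivative of 20 | C[Si](C)(C)OC[C@@H](C(=C)CO[Si](C)(C)C(C)(C)C)[C@H](O[Si](C)(C)C(C)(C)C)/C=C(/C)CC[C@H](B1OC(C)(C)C(C)(C)O1)OC(=O)c1c(C(C)C)cc(C(C)C)cc1C(C)C
F11 | step 16 | alkenyllithium from 27 (Li cis to the ether oxygen) | [Li]/C(CO[Si](C)(C)C(C)(C)C)=C\OCc1ccc(OC)cc1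
F12 | step 12 | methyl (E)-3-methoxyacrylate | COC(=O)/C=C/OC
F13 | step 12 | methyl (Z)-2-bromo-3-methoxyacrylate | COC(=O)/C(Br)=C/OC
F14 | step 1 | (2Z)-5-(3,3-dimethyloxiran-2-yl)-3-methylpent-2-en-1-yl acetate (racemic epoxide) | CC(=O)OC/C=C(/C)CCC1OC1(C)C
A1 | alternative 1 | ten-membered lactone with C9/C14 acetonide | C=C1C(=O)O[C@@H]2/C=C(/C)CC/C=C3/COC(C)(C)O[C@@H]3[C@@H](OC(=O)[C@@H](C)CC)[C@@H]12
A2 | alternative 1 | seco diiodide (C2 alkyl iodide, C1 alkenyl iodide) | C=C1C(=O)O[C@H](/C=C(/C)CCI)[C@H]1[C@H](OC(=O)[C@@H](C)CC)[C@H]1OC(C)(C)OC/C1=C/I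
A3 | alternative 2 | ten-membered C6 carbinol with the 2-propenyl arm on C7 | O[C@@H]1/C=C(/C)CC/C=C2/COC(C)(C)O[C@@H]2[C@@H](O[Si](C)(C)C(C)(C)C)[C@H]1C(=C)CO[Si](CC)(CC)CC
A4 | alternative 2 | thirteen-membered diallyl ether (O links C6 and C13) | O1C/C(CO[Si](CC)(CC)CC)=C/[C@H](O[Si](C)(C)C(C)(C)C)[C@H]2OC(C)(C)OC/C2=C/CC/C(C)=C\C1
A5 | alternative 3 | ten-membered C6 carbinol with C9/C14 TBS ethers and C12 TES ether | O[C@@H]1/C=C(/C)CC/C=C(/CO[Si](C)(C)C(C)(C)C)[C@H](O[Si](C)(C)C(C)(C)C)[C@@H](OC(=O)[C@@H](C)CC)[C@H]1C(=C)CO[Si](CC)(CC)CC
A6 | alternative 3 | seco aldehyde with C5 (Z)-alkenyl iodide | O=C[C@H](C(=C)CO[Si](CC)(CC)CC)[C@H](OC(=O)[C@@H](C)CC)[C@@H](O[Si](C)(C)C(C)(C)C)/C(CO[Si](C)(C)C(C)(C)C)=C\CC/C(C)=C\I
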